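The flask holds 1.0 M of X and 0.900 M of G on 2.0 mM of L, and the G stands at 450 times the L.

    X + L → X.L (k1 = 9.9 /M/s)
    G + X.L ⇌ G.X.L (K2 = 28 /M, k2 = 6.9 /M/s)
    G.X.L → Q (k3 = 51 /s)
    Q → L + Z (k4 = 6.7 /s)
    G + Z → G.Z (k5 = 0.0015 /M/s)

X 1.0 M; G 0.900 M; L 2.0 mM; time 4.0 min

- the reaction counts as stopped when no species that holds the X changes by six tenths of a point or more over the second half of the time
- run time (flask): 4.0 min

* why nothing more happens at 4.0 min, or that something still does (forward and back rates have come level / no working catalyst is left / all of X has reacted / G has run out first / it is still moving)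
* how much Z there is at 4.0 min, in percent of the X charged
* how much G.Z there is at 4.0 min, in percent of the X charged

**End state.** G is charged below X, so G is the limiting reagent, and its charge, 90.0% of the X, caps Z. The question is how far the flask gets by 4.0 min.

**Cycle time.** Each L waits in turn for X, for G, and through the last two steps of the cycle. G.X.L falls back at 0.246 /s, far slower than its forward 51 /s, so that return is dropped. The cycle time, the sum of these waits at the current [X] and [G], is 0.431 s at the charge. X is consumed at [L] charged divided by this time.

**Two legs.** After 0.450 M has turned, the cycle time is 0.675 s. The mean of the two times gives 2.07 min for this leg. Reaching 0.700 M turned, the cycle time is 1.23 s, and this leg takes 1.98 min. The sum, 4.05 min, lies close to 4.0 min. By this reckoning X is then still turning at 0.0976 M/min, so the flask is still moving.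

**Side loss.** G.Z forms at 0.0015 /M/s times [G][Z]. Weighting the products at start, middle and end by 1, 4 and 1 gives 0.0570 M.

**Weak link.** That figure ignores what G.Z itself removes from G and Z. Taking half of it from both at the middle and all of it at the end gives 0.0482 M. My reckoning therefore stands at 4.82% G.Z and 65.2% Z.

The forecast says it is still moving, with Z 65% (62% to 68%) and G.Z 5% (4.4% to 5.7%), on the ground that the “slow G + Z side reaction acts on molar concentrations for minutes”.

**Result.** The simulation gives it is still moving, with Z 64.9% and G.Z 5.01%.

**Second flask.** With the 30% of X and 17% of G left at 4.0 min, the cycle time of the flask is 1.47 s. The wait on G makes up 65.6% of it, and X.L, the resting state, holds 65.6% of the catalyst. The neighbour flask, the same in all other charges, has 5.0 × 10⁻⁴ M of L and starts with the same 0.431 s, so a first pass turns 0.278 M. The cycle time there is 0.542 s, and the mean with 0.431 s gives 0.247 M turned. At 4.00 min, the neighbour flask holds X 74.9%, Z 22.0% and G.Z 3.06%.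

The rate constants are those of an exercise.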